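**Strategy.** Each trans-2,3-diaryl-2,3-dihydrobenzofuran is cut at O1–C2 and C3–C3a into an E-stilbene and one o-quinone diazide carbene, used three times, with Heck reactions regrowing the next stilbene. For ring A (the dihydrobenzofuran carrying the 3,5-dihydroxyphenyl group) the carbene adduct is isolated as a spiro[2.5]octadienone whose cyclopropane holds C3a, C3 and C2. The key step is a Lewis-acid Cloke–Wilson 1,3-shift that expands this cyclopropane by two atoms into the ring O1–C2–C3–C3a–C7a. It exploits the cation-stabilising 4-oxyphenyl group on C2 and the rearomatisation of the C7a carbonyl ring, forms O1–C2 and sets C2 trans to C3.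

Key step: step 7

Ring labels: ring A = terminal dihydrobenzofuran with the 3,5-dioxygenated phenyl group on C3; ring B = central dihydrobenzofuran; ring C = dihydrobenzofuran that carries the styryl group on C4.

Assumption: Rh2(S-TCPTTL)4, dirhodium tetrakis[N-tetrachlorophthaloyl-(S)-tert-leucinate], is taken to deliver the R configuration at the carbon that becomes C3 of ring A; if its sense of induction is the opposite, the two catalyst enantiomers are exchanged throughout.

Step 1
Reactants: 1 1-bromo-3,5-dimethoxybenzene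
Product: 2 1-bromo-3,5-dimethoxy-2-nitrobenzene
Conditions: HNO3 (70 %, 1.05 equiv), AcOH, 10 °C
Reagents that add atoms: nitric acid, O[N+](=O)[O-]
Why: Electrophilic aromatic nitration should occur at C2, para to one methoxy group and ortho to the other, in preference to the position between the two methoxy groups, and the minor 4-nitro isomer is removed by crystallisation.

Step 2
Reactants: 2 1-bromo-3,5-dimethoxy-2-nitrobenzene
Product: 3 5-bromo-4-nitrobenzene-1,3-diol
Conditions: BBr3 (4 equiv), CH2Cl2, −78 °C → rt; H2O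
Reagents that add atoms: none
Why: Lewis-acid ether cleavage with BBr3 removes both aryl methyl groups as bromomethane while the nitro group and the aryl bromide are inert.

Step 3
Reactants: 3 5-bromo-4-nitrobenzene-1,3-diol
Product: 4 3-bromo-5-hydroxy-4-nitrophenyl pivalate
Conditions: PivCl (1.0 equiv), Et3N (1.1 equiv), CH2Cl2, −20 °C
Reagents that add atoms: pivaloyl chloride, CC(C)(C)C(=O)Cl
Why: Selective O-acylation is expected because the hydroxyl ortho to the nitro group is held in an intramolecular hydrogen bond, so the freer para-hydroxyl is pivaloylated first with one equivalent of acid chloride.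

Step 4
Reactants: 4 3-bromo-5-hydroxy-4-nitrophenyl pivalate
Product: 5 4-amino-3-bromo-5-hydroxyphenyl pivalate
Conditions: H2 (1 atm), sulfided 5 % Pt/C, EtOAc, rt
Reagents that add atoms: none
Why: Catalytic hydrogenation of the nitro group over sulfided platinum is chemoselective and should leave the aryl bromide and the aryl ester untouched; the air-sensitive aminophenol is used at once.

Step 5
Reactants: 5 4-amino-3-bromo-5-hydroxyphenyl pivalate
Product: 6 5-bromo-4-diazo-3-oxocyclohexa-1,5-dien-1-yl pivalate (o-quinone diazide)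
Conditions: tBuONO (1.2 equiv), AcOH (10 mol %), THF, 0 °C, dark
Reagents that add atoms: tert-butyl nitrite, CC(C)(C)ON=O
Why: Diazotisation of the o-aminophenol gives a diazonium ion that loses the ortho-phenol proton to form the neutral o-quinone diazide, and the pivalate on the para-oxygen rules out the para-quinone diazide tautomer.

Step 6
Reactants: 6 5-bromo-4-diazo-3-oxocyclohexa-1,5-dien-1-yl pivalate; 7 (E)-resveratrol triacetate
Product: 8 (1R,2R,3R)-1-(4-acetoxyphenyl)-2-(3,5-diacetoxyphenyl)-8-bromo-4-oxospiro[2.5]octa-5,7-dien-6-yl pivalate (trans-diaryl spirocyclopropane drawn with C=O syn to the 4-acetoxyphenyl group)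
Conditions: Rh2(S-TCPTTL)4 (1 mol %), 7 (2 equiv), PhCF3, 10 °C, slow addition of 6, dark; cold filtration through deactivated silica, crystallisation at −20 °C
Reagents that add atoms: none
Why: Dirhodium-catalysed loss of N2 gives an electrophilic carbene that cyclopropanates the E-alkene stereospecifically, so the two aryl groups stay trans, the chiral carboxylate ligands select the alkene face and thereby fix the carbon that becomes C3 of ring A, the spiro centre (either epimer serves) disappears in step 7, and the weakly donating acetoxy group should keep 8 from ionising before it is isolated.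

Step 7
Reactants: 8 (1R,2R,3R)-spirocyclopropane
Product: 9 (2R,3R)-2-(4-acetoxyphenyl)-4-bromo-3-(3,5-diacetoxyphenyl)-2,3-dihydrobenzofuran-6-yl pivalate (ring-A bromide)
Conditions: Sc(OTf)3 (5 mol %), CH2Cl2, −20 °C → rt
Reagents that add atoms: none
Why: Sc(OTf)3 binds the dienone oxygen and the spiro C3a–C2 bond, the one to the carbon carrying the 4-acetoxyphenyl group, ionises to an aryloxide and a 4-acyloxybenzyl cation, with rearomatisation of the six-membered ring as the driving force. The aryloxide oxygen then closes on that cation in a 5-exo-trig mode (the cation is the exocyclic carbon of a quinone-methide-like system), so the cyclopropane C3a–C3–C2 becomes the ring O1–C2–C3–C3a–C7a, two atoms larger. The closest known reaction type is the Lewis-acid Cloke–Wilson rearrangement of donor-substituted cyclopropyl ketones and spirocyclopropane 1,3-diones to 2,3-dihydrofurans. C3 is not touched and keeps the configuration set by the catalyst in step 6, while C2 is set by closure anti to the C3 aryl group and, since ionisation of C2–O1 is reversible under the Lewis acid, by the thermodynamic preference for the trans isomer. The step needs cleavage of the cyclopropane bond to C2 and not of that to C3, which the substrate secures through the para-oxygen donor on the C2 aryl group against two meta-acyloxy groups on the C3 aryl group.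

Step 8
Reactants: 9 ring-A bromide; 10 4-(tert-butyldimethylsilyloxy)styrene
Product: 11 (2R,3R)-2-(4-acetoxyphenyl)-3-(3,5-diacetoxyphenyl)-4-[(E)-4-(tert-butyldimethylsilyloxy)styryl]-2,3-dihydrobenzofuran-6-yl pivalate (ring-A stilbene)
Conditions: 10 (1.5 equiv), Pd(P(tBu)3)2 (5 mol %), Cy2NMe (1.5 equiv), 1,4-dioxane, 50 °C
Reagents that add atoms: none
Why: Mizoroki–Heck arylation at the terminal alkene carbon followed by syn β-hydride elimination should give the E-stilbene, and the amine base spares the aryl esters, the silyl ether and both stereocentres.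

Step 9
Reactants: 11 ring-A stilbene; 6 o-quinone diazide
Product: 13 (2S,3S)-4-bromo-2-[4-(tert-butyldimethylsilyloxy)phenyl]-3-[ring A of 9 bonded through its C4]-2,3-dihydrobenzofuran-6-yl pivalate (ring-A–ring-B bromide), via spirocyclopropane 12 (not isolated)
Conditions: 6 (2 equiv, slow addition), Rh2(R-TCPTTL)4 (2 mol %), PhCF3, 0 °C → 40 °C, dark
Reagents that add atoms: none
Why: The same carbene transfer gives spirocyclopropane 12, whose bond to the carbon bearing the strongly donating 4-silyloxyphenyl group ionises spontaneously (Cloke–Wilson ring expansion) so that oxygen closes on that carbon; the carbene is expected to approach the alkene face anti to the 3,5-diacetoxyphenyl group on the neighbouring C3 of ring A, a substrate bias that the (R)-catalyst is chosen to reinforce and that sets C3 of ring B as S, and closure anti to the C3 substituent sets C2 trans.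

Step 10
Reactants: 13 ring-A–ring-B bromide; 10 4-(tert-butyldimethylsilyloxy)styrene
Product: 14 analogue of 13 with an (E)-4-(tert-butyldimethylsilyloxy)styryl group in place of bromine on C4 of ring B (ring-B stilbene)
Conditions: 10 (1.5 equiv), Pd(P(tBu)3)2 (5 mol %), Cy2NMe (1.5 equiv), 1,4-dioxane, 60 °C
Reagents that add atoms: none
Why: A second Mizoroki–Heck reaction at the aryl bromide of ring B should give the E-stilbene without touching the four stereocentres or the protecting groups.

Step 11
Reactants: 14 ring-B stilbene; 6 o-quinone diazide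
Product: 16 (2R,3R)-4-bromo-2-[4-(tert-butyldimethylsilyloxy)phenyl]-3-[ring B of 14 bonded through its C4]-2,3-dihydrobenzofuran-6-yl pivalate (ring-C bromide), via spirocyclopropane 15 (not isolated)
Conditions: 6 (2 equiv, slow addition), Rh2(S-TCPTTL)4 (2 mol %), PhCF3, 0 °C → 40 °C, dark
Reagents that add atoms: none
Why: Carbene transfer and spontaneous Cloke–Wilson ring expansion repeat on the only alkene present; approach anti to the ring-A benzofuranyl group on C3 of ring B, reinforced by the (S)-catalyst, should set C3 of ring C as R, and closure anti to it sets C2 trans.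

Step 12
Reactants: 16 ring-C bromide; 17 3,4-diacetoxystyrene
Product: 18 fully protected target (pentaacetate tripivalate bis-silyl ether of 19)
Conditions: 17 (1.5 equiv), Pd(P(tBu)3)2 (5 mol %), Cy2NMe (1.5 equiv), 1,4-dioxane, 60 °C
Reagents that add atoms: none
Why: The third Mizoroki–Heck reaction should install the E-configured 3,4-diacetoxystyryl group on C4 of ring C under the same mild amine-base conditions.

Step 13
Reactants: 18 fully protected target
Product: 19 CNP0099535.1
Conditions: NaOMe (15 equiv), MeOH/THF 2:1 (degassed), argon, 0 °C → rt; AcOH quench at 0 °C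
Reagents that add atoms: none
Why: Zemplén-type methanolysis should cleave the five aryl acetates, the three aryl pivalates and the two aryl silyl ethers in one operation, exclusion of oxygen protects the catechol and the stilbene, and no stereocentre is at risk because all three trans-2,3-diaryl rings are the thermodynamic isomers.

**Compound list**

1 | 1-bromo-3,5-dimethoxybenzene | COc1cc(Br)cc(OC)c1 | starting material
2 | 1-bromo-3,5-dimethoxy-2-nitrobenzene | COc1cc(OC)c([N+](=O)[O-])c(Br)c1 | intermediate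
3 | 5-bromo-4-nitrobenzene-1,3-diol | Oc1cc(O)c([N+](=O)[O-])c(Br)c1 | intermediate
4 | 3-bromo-5-hydroxy-4-nitrophenyl pivalate | CC(C)(C)C(=O)Oc1cc(O)c([N+](=O)[O-])c(Br)c1 | intermediate
5 | 4-amino-3-bromo-5-hydroxyphenyl pivalate | CC(C)(C)C(=O)Oc1cc(O)c(N)c(Br)c1 | intermediate
6 | 5-bromo-4-diazo-3-oxocyclohexa-1,5-dien-1-yl pivalate (o-quinone diazide) | CC(C)(C)C(=O)OC1=CC(=O)C(=[N+]=[N-])C(Br)=C1 | intermediate
7 | (E)-resveratrol triacetate, (E)-3,5,4'-triacetoxystilbene | CC(=O)Oc1ccc(/C=C/c2cc(OC(C)=O)cc(OC(C)=O)c2)cc1 | starting material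
8 | (1R,2R,3R)-1-(4-acetoxyphenyl)-2-(3,5-diacetoxyphenyl)-8-bromo-4-oxospiro[2.5]octa-5,7-dien-6-yl pivalate | O=C1C=C(OC(=O)C(C)(C)C)C=C(Br)[C@]12[C@@H](c1cc(OC(C)=O)cc(OC(C)=O)c1)[C@@H]2c1ccc(OC(C)=O)cc1 | intermediate
9 | (2R,3R)-2-(4-acetoxyphenyl)-4-bromo-3-(3,5-diacetoxyphenyl)-2,3-dihydrobenzofuran-6-yl pivalate | Brc1cc(OC(=O)C(C)(C)C)cc2c1[C@@H](c1cc(OC(C)=O)cc(OC(C)=O)c1)[C@H](c1ccc(OC(C)=O)cc1)O2 | intermediate
10 | 4-(tert-butyldimethylsilyloxy)styrene | C=Cc1ccc(O[Si](C)(C)C(C)(C)C)cc1 | starting material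
11 | (2R,3R)-2-(4-acetoxyphenyl)-3-(3,5-diacetoxyphenyl)-4-[(E)-4-(tert-butyldimethylsilyloxy)styryl]-2,3-dihydrobenzofuran-6-yl pivalate | CC(C)(C)[Si](C)(C)Oc1ccc(/C=C/c2cc(OC(=O)C(C)(C)C)cc3c2[C@@H](c2cc(OC(C)=O)cc(OC(C)=O)c2)[C@H](c2ccc(OC(C)=O)cc2)O3)cc1 | intermediate
12 | spirocyclopropane from 6 and the alkene of 11: trans cyclopropane, the carbon bearing the ring-A benzofuranyl group has the configuration that becomes (3S) of ring B, drawn with C=O syn to the silyloxyphenyl group | CC(C)(C)[Si](C)(C)Oc1ccc([C@H]2[C@@]3(C(=O)C=C(OC(=O)C(C)(C)C)C=C3Br)[C@@H]2c2cc(OC(=O)C(C)(C)C)cc3c2[C@@H](c2cc(OC(C)=O)cc(OC(C)=O)c2)[C@H](c2ccc(OC(C)=O)cc2)O3)cc1 | intermediate (not isolated)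
13 | ring-A–ring-B bromide: ring B (2S,3S) with 4-bromo, 6-pivaloyloxy and 2-[4-(tert-butyldimethylsilyloxy)phenyl], bonded at C3 to C4 of ring A (2R,3R; as in 9) | CC(C)(C)[Si](C)(C)Oc1ccc([C@H]2Oc3cc(OC(=O)C(C)(C)C)cc(Br)c3[C@@H]2c2cc(OC(=O)C(C)(C)C)cc3c2[C@@H](c2cc(OC(C)=O)cc(OC(C)=O)c2)[C@H](c2ccc(OC(C)=O)cc2)O3)cc1 | intermediate
14 | ring-B stilbene: 13 with (E)-4-(tert-butyldimethylsilyloxy)styryl in place of Br on C4 of ring B | CC(C)(C)[Si](C)(C)Oc1ccc([C@H]2Oc3cc(OC(=O)C(C)(C)C)cc(/C=C/c4ccc(O[Si](C)(C)C(C)(C)C)cc4)c3[C@@H]2c2cc(OC(=O)C(C)(C)C)cc3c2[C@@H](c2cc(OC(C)=O)cc(OC(C)=O)c2)[C@H](c2ccc(OC(C)=O)cc2)O3)cc1 | intermediate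
15 | spirocyclopropane from 6 and the alkene of 14: trans cyclopropane, the carbon bearing the ring-B benzofuranyl group has the configuration that becomes (3R) of ring C, drawn with C=O syn to the silyloxyphenyl group | CC(C)(C)[Si](C)(C)Oc1ccc([C@H]2Oc3cc(OC(=O)C(C)(C)C)cc([C@@H]4[C@@]5(C(=O)C=C(OC(=O)C(C)(C)C)C=C5Br)[C@H]4c4ccc(O[Si](C)(C)C(C)(C)C)cc4)c3[C@@H]2c2cc(OC(=O)C(C)(C)C)cc3c2[C@@H](c2cc(OC(C)=O)cc(OC(C)=O)c2)[C@H](c2ccc(OC(C)=O)cc2)O3)cc1 | intermediate (not isolated)
16 | ring-C bromide: ring C (2R,3R) with 4-bromo, 6-pivaloyloxy and 2-[4-(tert-butyldimethylsilyloxy)phenyl], bonded at C3 to C4 of ring B (2S,3S), which is bonded at C3 to C4 of ring A (2R,3R) | CC(C)(C)[Si](C)(C)Oc1ccc([C@H]2Oc3cc(OC(=O)C(C)(C)C)cc([C@@H]4c5c(Br)cc(OC(=O)C(C)(C)C)cc5O[C@H]4c4ccc(O[Si](C)(C)C(C)(C)C)cc4)c3[C@@H]2c2cc(OC(=O)C(C)(C)C)cc3c2[C@@H](c2cc(OC(C)=O)cc(OC(C)=O)c2)[C@H](c2ccc(OC(C)=O)cc2)O3)cc1 | intermediate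
17 | 3,4-diacetoxystyrene | C=Cc1ccc(OC(C)=O)c(OC(C)=O)c1 | starting material
18 | fully protected target: 16 with (E)-3,4-diacetoxystyryl in place of Br on C4 of ring C (pentaacetate, tripivalate, bis-silyl ether) | CC(C)(C)[Si](C)(C)Oc1ccc([C@H]2Oc3cc(OC(=O)C(C)(C)C)cc([C@@H]4c5c(/C=C/c6ccc(OC(C)=O)c(OC(C)=O)c6)cc(OC(=O)C(C)(C)C)cc5O[C@H]4c4ccc(O[Si](C)(C)C(C)(C)C)cc4)c3[C@@H]2c2cc(OC(=O)C(C)(C)C)cc3c2[C@@H](c2cc(OC(C)=O)cc(OC(C)=O)c2)[C@H](c2ccc(OC(C)=O)cc2)O3)cc1 | intermediate
19 | CNP0099535.1: 4-[(E)-2-{(2R,3R)-6-hydroxy-2-(4-hydroxyphenyl)-3-[(2S,3S)-6-hydroxy-2-(4-hydroxyphenyl)-3-[(2R,3R)-3-(3,5-dihydroxyphenyl)-6-hydroxy-2-(4-hydroxyphenyl)-2,3-dihydrobenzofuran-4-yl]-2,3-dihydrobenzofuran-4-yl]-2,3-dihydrobenzofuran-4-yl}ethenyl]benzene-1,2-diol | Oc1ccc([C@H]2Oc3cc(O)cc([C@@H]4c5c(/C=C/c6ccc(O)c(O)c6)cc(O)cc5O[C@H]4c4ccc(O)cc4)c3[C@@H]2c2cc(O)cc3c2[C@@H](c2cc(O)cc(O)c2)[C@H](c2ccc(O)cc2)O3)cc1 | target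

**Step count and risks**

Total step count: 13. Longest linear sequence: 13 steps (1 to 19); compounds 7, 10 and 17 are purchased and 6 is used three times.

Steps most likely to fail:

Step 6. The catalyst may discriminate poorly between the two faces of an E-1,2-diarylalkene, and the cyclopropane may ionise during isolation (the latter would only telescope steps 6 and 7). The fallback replaces asymmetric catalysis by resolution. It sets out from 6 and 7: the achiral catalyst Rh2(esp)2, dirhodium bis(α,α,α′,α′-tetramethyl-1,3-benzenedipropionate), should give the racemic cyclopropane, that is 8 together with its enantiomer, the (1S,2S,3S)-spirocyclopropane F1. Ring expansion with Sc(OTf)3 as in step 7 then gives 9 together with its enantiomer, the (2S,3S)-ring-A bromide F2. Preparative chromatography on a chiral stationary phase separates the two, and the route is rejoined at 9.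

Step 9. Capture of the carbene by the crowded, ortho-substituted stilbene may be slow, so that carbene self-coupling takes over, and facial selectivity may erode if catalyst and substrate preferences do not add up. The fallback gives up reagent control for substrate control plus separation of diastereomers. It sets out from 11 (with 6): the more robust achiral Rh2(esp)2 at 40 °C with syringe-pump addition of 6 lets both alkene faces react. This gives 12 and the spirocyclopropane formed on the other alkene face F3 (neither isolated), and after ring expansion 13 and its ring-B (2R,3R) diastereomer F4. These are diastereomers and are separated on silica, and the route is rejoined at 13.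

Step 11. The same two processes threaten the third carbene transfer, on a still larger substrate, together with competing attack of the carbene on the electron-rich silyloxyphenyl ring of ring B. The fallback is again substrate control plus separation. It sets out from 14 (with 6): Rh2(esp)2 at 40 °C gives 15 and the spirocyclopropane formed on the other alkene face F5 (neither isolated), and after ring expansion 16 and its ring-C (2S,3S) diastereomer F6. Chromatography on silica separates them, and the route is rejoined at 16.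

**Further compounds**

F1 | step 6 | (1S,2S,3S)-spirocyclopropane, enantiomer of 8 | O=C1C=C(OC(=O)C(C)(C)C)C=C(Br)[C@@]12[C@H](c1cc(OC(C)=O)cc(OC(C)=O)c1)[C@H]2c1ccc(OC(C)=O)cc1
F2 | step 6 | (2S,3S)-ring-A bromide, enantiomer of 9 | Brc1cc(OC(=O)C(C)(C)C)cc2c1[C@H](c1cc(OC(C)=O)cc(OC(C)=O)c1)[C@@H](c1ccc(OC(C)=O)cc1)O2
F3 | step 9 | other-face spirocyclopropane, epimer of 12 at the three cyclopropane carbons | CC(C)(C)[Si](C)(C)Oc1ccc([C@@H]2[C@]3(C(=O)C=C(OC(=O)C(C)(C)C)C=C3Br)[C@H]2c2cc(OC(=O)C(C)(C)C)cc3c2[C@@H](c2cc(OC(C)=O)cc(OC(C)=O)c2)[C@H](c2ccc(OC(C)=O)cc2)O3)cc1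
F4 | step 9 | ring-B (2R,3R) diastereomer of 13 | CC(C)(C)[Si](C)(C)Oc1ccc([C@@H]2Oc3cc(OC(=O)C(C)(C)C)cc(Br)c3[C@H]2c2cc(OC(=O)C(C)(C)C)cc3c2[C@@H](c2cc(OC(C)=O)cc(OC(C)=O)c2)[C@H](c2ccc(OC(C)=O)cc2)O3)cc1
F5 | step 11 | other-face spirocyclopropane, epimer of 15 at the three cyclopropane carbons | CC(C)(C)[Si](C)(C)Oc1ccc([C@H]2Oc3cc(OC(=O)C(C)(C)C)cc([C@H]4[C@]5(C(=O)C=C(OC(=O)C(C)(C)C)C=C5Br)[C@@H]4c4ccc(O[Si](C)(C)C(C)(C)C)cc4)c3[C@@H]2c2cc(OC(=O)C(C)(C)C)cc3c2[C@@H](c2cc(OC(C)=O)cc(OC(C)=O)c2)[C@H](c2ccc(OC(C)=O)cc2)O3)cc1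
F6 | step 11 | ring-C (2S,3S) diastereomer of 16 | CC(C)(C)[Si](C)(C)Oc1ccc([C@H]2Oc3cc(OC(=O)C(C)(C)C)cc([C@H]4c5c(Br)cc(OC(=O)C(C)(C)C)cc5O[C@@H]4c4ccc(O[Si](C)(C)C(C)(C)C)cc4)c3[C@@H]2c2cc(OC(=O)C(C)(C)C)cc3c2[C@@H](c2cc(OC(C)=O)cc(OC(C)=O)c2)[C@H](c2ccc(OC(C)=O)cc2)O3)cc1
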